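**Retrosynthetic overview**

1. Labels: ring A = chromone benzo ring, ring B = pyranone, ring C = cyclopentene (Cq, chromone C3, chromone C2, Cx, Cy), ring D = oxygen-bridged ring (Bq, Cx, Cy, Bh, O), ring E = methylhydroquinone ring (O8 = its phenol oxygen beside Bq), ring F = 2,6-dihydroxyphenyl on Bq; Cq = C(OH)CO2Me carbon, Cx / Cy = bridge CH on chromone C2 / on Cq, Bh = CH–O bridgehead, Bq = aryl-bearing O-bridgehead.
2. Feature: chromone C2 and C3 each belong to both ring B and ring C, so cutting O1–C2 and C3–Cq opens both rings to a 2,6-dihydroxyaryl ynone on Cx and an α-ketoester on Cy, held exo-cis on ring D; a Pd(OAc)2/bipyridine oxypalladation–carbonyl addition cascade closes B, then C.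
3. Ynone ketoester ⇐ exo-cis three-component coupling (zerovalent palladium) of a resolved oxabenzonorbornadiene with methyl 2-bromoacrylate (latent ketoester, unveiled last by dihydroxylation/periodate) and a ring A propargylic alcohol (latent ynone).
4. Oxabenzonorbornadiene ⇐ intramolecular aryne–furan Diels–Alder; a t-Bu2Si tether from O8 to one ring F oxygen fixes the regiochemistry and then stays on as a protecting group.
5. Ring order: E and F (purchased) → D (aryne/furan) → A (purchased) → B and C together (key step) → desilylation.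

Key step: step 20

Remark: the enantiomers separated in step 9 are assumed to be assignable by X-ray diffraction (anomalous scattering of silicon) or ECD; the enantiomer with Bq S and Bh R is carried on.

**Route**

Step 1
Reactants: 1 4-hydroxy-3-methylbenzaldehyde; 2 3-methylbutane-1,3-diol
Product: 3 4-(3-hydroxy-3-methylbutoxy)-3-methylbenzaldehyde
Conditions: PPh3, DIAD, THF, 0 °C → rt
Reagents that add atoms: none
Why: Mitsunobu etherification: the acidic para-formylphenol is alkylated by the primary hydroxyl of the diol, while the tertiary hydroxyl cannot be activated and stays free.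

Step 2
Reactants: 3
Product: 5 4-(3-hydroxy-3-methylbutoxy)-3-methylphenol, via aryl formate 4 (not isolated)
Conditions: mCPBA, CH2Cl2, rt; then K2CO3 (cat.), MeOH, 0 °C
Reagents that add atoms: mCPBA, OOC(=O)c1cccc(Cl)c1
Why: Baeyer–Villiger (Dakin-type) oxidation of an electron-rich aryl aldehyde proceeds with aryl migration to the formate, which is methanolysed in the same flask; the tertiary alcohol is inert.

Step 3
Reactants: 5
Product: 6 2-bromo-4-(3-hydroxy-3-methylbutoxy)-5-methylphenol
Conditions: NBS, i-Pr2NH (10 mol %), CH2Cl2, 0 °C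
Reagents that add atoms: N-bromosuccinimide, O=C1CCC(=O)N1Br
Why: Amine-catalysed electrophilic ortho-bromination of the phenol should go to the open ortho position (para to CH3) and not to the one between OH and CH3, which leaves a ring hydrogen flanked by Br and the alkoxy group for the later aryne formation.

Step 4
Reactants: 7 2-bromoresorcinol; 8 2-(furan-2-yl)-4,4,5,5-tetramethyl-1,3,2-dioxaborolane
Product: 9 2-(furan-2-yl)benzene-1,3-diol
Conditions: Pd(OAc)2 (3 mol %), SPhos (6 mol %), K3PO4, 1,4-dioxane/H2O, 80 °C
Reagents that add atoms: none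
Why: Suzuki–Miyaura coupling; the biarylphosphine ligand handles the hindered, electron-rich di-ortho-oxygenated bromide and the pinacol ester limits protodeboronation of the 2-furyl boron partner.

Step 5
Reactants: 6; 9 (3 equiv)
Product: 11 di-tert-butyl[2-bromo-4-(3-hydroxy-3-methylbutoxy)-5-methylphenoxy][2-(furan-2-yl)-3-hydroxyphenoxy]silane, via silyl triflate 10 (not isolated)
Conditions: t-Bu2Si(OTf)2 (1.05 equiv), Et3N, CH2Cl2, −78 °C; then 9 (3 equiv), imidazole, DMF, 0 → 40 °C
Reagents that add atoms: di-tert-butylsilyl bis(trifluoromethanesulfonate), CC(C)(C)[Si](OS(=O)(=O)C(F)(F)F)(OS(=O)(=O)C(F)(F)F)C(C)(C)C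
Why: Two successive substitutions at silicon: the ortho-bromophenoxide displaces the first triflate at −78 °C, where the hindered tertiary hydroxyl should not react with the di-tert-butylsilyl electrophile, and an excess of the symmetrical diol then displaces the second triflate once only (excess 9 is recovered).

Step 6
Reactants: 11
Product: 12 di-tert-butyl[2-bromo-4-(3-hydroxy-3-methylbutoxy)-5-methylphenoxy][3-(tert-butyldimethylsilyloxy)-2-(furan-2-yl)phenoxy]silane
Conditions: TBSCl, imidazole, DMF, rt
Reagents that add atoms: tert-butyldimethylsilyl chloride, CC(C)(C)[Si](C)(C)Cl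
Why: Imidazole-promoted silylation of the remaining phenol; TBSCl does not silylate the tertiary alcohol under these conditions.

Step 7
Reactants: 12
Product: 14 racemic oxabenzonorbornadiene tertiary alcohol (ring F on Bq; O8 and one ring F oxygen bridged by Si(t-Bu)2; other ring F oxygen as TBS ether), via aryne 13 (not isolated)
Conditions: LiTMP (2.5 equiv), THF (0.005 M), −78 → −20 °C; NH4Cl
Reagents that add atoms: none
Why: LiTMP, after forming the tertiary alkoxide, removes the ring hydrogen flanked by Br and the alkoxy group, loss of LiBr gives the aryne, and the tethered furan traps it in an intramolecular Diels–Alder reaction (silicon-tethered aryne–furan cycloaddition) in which the tether joins furan C2 to the aryne carbon next to the silyloxy group through an eight-membered ring, so ring F ends on the bridgehead beside O8; the two bridgehead stereocentres form together as a racemate with the relative configuration imposed by the bicycle.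

Step 8
Reactants: 14
Product: 15 racemic oxabenzonorbornadiene acetate (side chain OCH2CH2C(CH3)2OAc)
Conditions: Ac2O, DMAP, Et3N, CH2Cl2, 35 °C
Reagents that add atoms: acetic anhydride, CC(=O)OC(C)=O
Why: DMAP-catalysed acyl transfer (Steglich-type acylation) is the standard way to esterify a tertiary alcohol and leaves the aryl silyl ethers and the strained alkene untouched.

Step 9
Reactants: 15
Product: 16 oxabenzonorbornadiene acetate as the single enantiomer with Bq S and Bh R
Conditions: preparative SFC on an amylose tris(3,5-dimethylphenylcarbamate) stationary phase, CO2/i-PrOH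
Reagents that add atoms: none
Why: Chromatography on a chiral stationary phase separates the enantiomers of a rigid, configurationally stable bicycle without changing a bond, and the chosen enantiomer fixes the absolute configuration of every later stereocentre.

Step 10
Reactants: 17 3,5-dihydroxybenzyl alcohol
Product: 18 1,3-bis(methoxymethoxy)-5-[(methoxymethoxy)methyl]benzene
Conditions: MOMCl (3.6 equiv), i-Pr2NEt, CH2Cl2, 0 °C → reflux
Reagents that add atoms: chloromethyl methyl ether, COCCl
Why: O-alkylation of all three hydroxyls gives acetal ethers that direct, and survive, the lithiation of the next step.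

Step 11
Reactants: 18
Product: 20 2,6-bis(methoxymethoxy)-4-[(methoxymethoxy)methyl]benzaldehyde, via aryllithium 19 (not isolated)
Conditions: n-BuLi, TMEDA, THF, −20 → 0 °C; DMF, −78 °C → rt; NH4Cl
Reagents that add atoms: N,N-dimethylformamide, CN(C)C=O
Why: Directed ortho-metalation removes the ring hydrogen flanked by the two aryl OMOM groups (doubly activated) and the aryllithium is formylated by DMF.

Step 12
Reactants: 20
Product: 21 2,6-dihydroxy-4-(hydroxymethyl)benzaldehyde
Conditions: HCl (3 M aq.), MeOH, 50 °C
Reagents that add atoms: none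
Why: Acid-catalysed acetal exchange with methanol removes all three MOM groups; the doubly hydrogen-bonded aldehyde is stable to these conditions.

Step 13
Reactants: 21
Product: 22 2,6-bis(tert-butyldimethylsilyloxy)-4-[(tert-butyldimethylsilyloxy)methyl]benzaldehyde
Conditions: TBSCl (3.5 equiv), imidazole, DMF, rt
Reagents that add atoms: tert-butyldimethylsilyl chloride, CC(C)(C)[Si](C)(C)Cl
Why: Imidazole-promoted silylation of the two phenols and the primary alcohol.

Step 14
Reactants: 22
Product: 23 racemic 1-{2,6-bis(tert-butyldimethylsilyloxy)-4-[(tert-butyldimethylsilyloxy)methyl]phenyl}prop-2-yn-1-ol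
Conditions: ethynylmagnesium bromide, THF, −78 → −20 °C; NH4Cl
Reagents that add atoms: ethynylmagnesium bromide, C#C[Mg]Br
Why: Grignard addition of the small ethynyl nucleophile to the hindered aldehyde at low temperature, where aryl-to-alkoxide silyl migration is slow, gives the racemic propargylic alcohol, whose stereocentre is removed in step 17.

Step 15
Reactants: 16; 24 methyl 2-bromoacrylate (2 equiv); 23 (1.5 equiv, added slowly)
Product: 25 exo,exo-cis coupling product: C(=CH2)CO2Me on Cy and C≡C–CH(OH)–aryl (ring A) on Cx, both syn to the oxygen bridge; mixture of epimers at the propargylic carbinol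
Conditions: Pd(PPh3)4 (10 mol %), CuI (10 mol %), i-Pr2NEt, toluene, 60 °C
Reagents that add atoms: none
Why: Heck-type carbopalladation ended by Sonogashira-type alkynylation (three-component coupling of a strained bicyclic alkene): zerovalent palladium inserts into the C–Br bond, the vinylpalladium adds syn to the exo face and delivers the vinyl group to the alkene carbon remote from the aryl-substituted bridgehead, and the resulting norbornyl–palladium (no syn β-hydrogen, Pd–C–C–O dihedral near 90° so that β-oxygen elimination is disfavoured) is alkynylated through the copper acetylide with retention, which sets Cx and Cy exo and cis.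

Step 16
Reactants: 25
Product: 26 triol: Cy now carries C(OH)(CH2OH)CO2Me; mixture of carbinol epimers
Conditions: OsO4 (5 mol %), NMO, acetone/H2O, rt
Reagents that add atoms: osmium tetroxide, O=[Os](=O)(=O)=O (oxygen atoms, restored by N-methylmorpholine N-oxide, C[N+]1([O-])CCOCC1, and water, O)
Why: Catalytic OsO4/NMO syn-dihydroxylation attacks the only alkene (alkyne and arenes react far more slowly) and turns the acrylate into a glycol that is a base-stable mask of the α-ketoester; the new carbinol centre is removed in step 19.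

Step 17
Reactants: 26
Product: 27 ynone glycol: ring A aryl ketone conjugated to the alkyne on Cx, glycol on Cy unchanged
Conditions: MnO2 (activated, excess), CH2Cl2, rt
Reagents that add atoms: none
Why: MnO2 oxidises only the benzylic–propargylic alcohol and leaves the saturated glycol.

Step 18
Reactants: 27
Product: 28 ynone glycol with both ring A phenols free (2,6-dihydroxyaryl ynone)
Conditions: Bu4NF (2.2 equiv), AcOH (10 equiv), THF, −30 °C
Reagents that add atoms: none
Why: Fluoride desilylation is fastest for the two ring A aryl silyl ethers, whose phenoxides are the best leaving groups because they sit ortho to the ynone carbonyl, so the limited amount of fluoride should spare the hindered ring F silyl ether, the t-Bu2Si bridge and the alkyl silyl ether, while excess acetic acid keeps the freed phenol protonated so that it does not add to the ynone.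

Step 19
Reactants: 28
Product: 29 exo-cis ynone α-ketoester (key-step precursor): C≡C–C(=O)–(2,6-dihydroxy-4-TBSOCH2-phenyl) on Cx, C(=O)CO2Me on Cy
Conditions: NaIO4–SiO2, CH2Cl2, 0 °C → rt
Reagents that add atoms: none
Why: Periodate glycol cleavage (Malaprade reaction) releases the ketone under neutral conditions, so the acidic endo Cy–H, which lies anti-periplanar to the Bh–O bond, is not removed and neither epimerisation nor opening of the oxygen bridge should occur; the product is used at once.

Step 20
Reactants: 29
Product: 30 partly silylated aspergichromone B (rings B and C closed; Cq S, Cx R, Cy R, Bh R, Bq S)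
Conditions: Pd(OAc)2 (10 mol %), 2,2'-bipyridine (12 mol %), THF, 45 °C
Reagents that add atoms: none
Why: The bipyridine–Pd(OAc)2 complex binds the ynone triple bond and the hydrogen-bonded ring A phenol adds anti to the metal at the beta carbon (the one on Cx), a 6-endo-dig oxypalladation that closes ring B and leaves a chromon-3-yl–palladium bond in the plane of the new ring and cis to Cx. This vinyl–palladium bond then adds across the neighbouring ketone C=O of the α-ketoester on Cy (5-exo-trig at the carbonyl, ring C), and the acetic acid released in the first event protonates the palladium alkoxide, so the divalent catalyst returns without a redox step. The closest known chemistry is the family of bipyridine-ligated divalent-palladium cascades in which nucleopalladation of an alkyne (oxygen or nitrogen nucleophile) is ended by 1,2-addition of the vinyl–palladium bond to a tethered aldehyde, ketone or nitrile, together with the 6-endo closure of 2-hydroxyaryl ynones to chromones by electrophilic metals and halogens. The only new stereocentre, Cq, is set by the substrate: both arms are exo and cis, and the ketone is expected to react through the rotamer that turns its oxygen toward the oxygen bridge and the bulkier CO2Me to the open convex face, which puts the Cq hydroxyl syn to the bridge as in the target. The step needs 6-endo rather than 5-exo phenol attack, which the ynone polarisation (electrophilic beta carbon) should secure, and carbonyl addition rather than protonation of the C–Pd bond, which the bipyridine ligand, the aprotic medium, the very electrophilic α-ketoester and the rigid exo-cis bicycle (C3 held within bonding distance of the ketone) should favour. Acetate is the only base present, which should spare the endo Cy–H and so the oxygen bridge.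

Step 21
Reactants: 30
Product: 31 aspergichromone B
Conditions: HF·pyridine, pyridine, THF, 0 °C → rt
Reagents that add atoms: none
Why: Pyridine-buffered HF cleaves the Si–O bonds of the alkyl and aryl silyl ethers and of the silylene bridge without the base that would open the oxygen bridge by elimination from Cx–H and without the strong acid that would ionise the Bq–O bond; the tertiary acetate and methyl ester are inert.

**Compound list**

1 | 4-hydroxy-3-methylbenzaldehyde | O=Cc1ccc(O)c(C)c1 | starting material
2 | 3-methylbutane-1,3-diol | CC(C)(O)CCO | starting material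
3 | 4-(3-hydroxy-3-methylbutoxy)-3-methylbenzaldehyde | O=Cc1ccc(OCCC(C)(C)O)c(C)c1 | intermediate
4 | 4-(3-hydroxy-3-methylbutoxy)-3-methylphenyl formate (not isolated) | O=COc1ccc(OCCC(C)(C)O)c(C)c1 | intermediate
5 | 4-(3-hydroxy-3-methylbutoxy)-3-methylphenol | Oc1ccc(OCCC(C)(C)O)c(C)c1 | intermediate
6 | 2-bromo-4-(3-hydroxy-3-methylbutoxy)-5-methylphenol | Oc1cc(C)c(OCCC(C)(C)O)cc1Br | intermediate
7 | 2-bromoresorcinol | Oc1cccc(O)c1Br | starting material
8 | 2-(furan-2-yl)-4,4,5,5-tetramethyl-1,3,2-dioxaborolane | CC1(C)OB(c2ccco2)OC1(C)C | starting material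
9 | 2-(furan-2-yl)benzene-1,3-diol | Oc1cccc(O)c1-c1ccco1 | intermediate
10 | [2-bromo-4-(3-hydroxy-3-methylbutoxy)-5-methylphenoxy]di-tert-butylsilyl trifluoromethanesulfonate (not isolated) | CC(C)(O)CCOc1cc(Br)c(O[Si](OS(=O)(=O)C(F)(F)F)(C(C)(C)C)C(C)(C)C)cc1C | intermediate
11 | di-tert-butyl[2-bromo-4-(3-hydroxy-3-methylbutoxy)-5-methylphenoxy][2-(furan-2-yl)-3-hydroxyphenoxy]silane | CC(C)(O)CCOc1cc(Br)c(O[Si](Oc2cccc(O)c2-c2ccco2)(C(C)(C)C)C(C)(C)C)cc1C | intermediate
12 | TBS ether of 11 at the free ring F phenol | CC(C)(O)CCOc1cc(Br)c(O[Si](Oc2cccc(O[Si](C)(C)C(C)(C)C)c2-c2ccco2)(C(C)(C)C)C(C)(C)C)cc1C | intermediate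
13 | aryne from 12 (formed as its lithium alkoxide, drawn neutral; not isolated) | CC(C)(O)CCOC1=C(C)C=C(O[Si](Oc2cccc(O[Si](C)(C)C(C)(C)C)c2-c2ccco2)(C(C)(C)C)C(C)(C)C)C#C1 | intermediate
14 | racemic 1,4-dihydro-1,4-epoxynaphthalene: ring F on C1 (Bq), O8 and one ring F oxygen bridged by Si(t-Bu)2, other ring F oxygen as TBS ether, 6-CH3, 5-OCH2CH2C(CH3)2OH | C1=CC2OC1(c3c(O[Si]4(C(C)(C)C)C(C)(C)C)cccc3O[Si](C)(C)C(C)(C)C)c1c(O4)cc(C)c(OCCC(C)(C)O)c12 | intermediate
15 | racemic acetate of 14 | C1=CC2OC1(c3c(O[Si]4(C(C)(C)C)C(C)(C)C)cccc3O[Si](C)(C)C(C)(C)C)c1c(O4)cc(C)c(OCCC(C)(C)OC(C)=O)c12 | intermediate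
16 | acetate 15 as the single enantiomer, Bq S and Bh R | C1=C[C@H]2O[C@]1(c3c(O[Si]4(C(C)(C)C)C(C)(C)C)cccc3O[Si](C)(C)C(C)(C)C)c1c(O4)cc(C)c(OCCC(C)(C)OC(C)=O)c12 | intermediate
17 | 3,5-dihydroxybenzyl alcohol | OCc1cc(O)cc(O)c1 | starting material
18 | 1,3-bis(methoxymethoxy)-5-[(methoxymethoxy)methyl]benzene | COCOCc1cc(OCOC)cc(OCOC)c1 | intermediate
19 | 2,6-bis(methoxymethoxy)-4-[(methoxymethoxy)methyl]phenyllithium (not isolated) | [Li]c1c(OCOC)cc(COCOC)cc1OCOC | intermediate
20 | 2,6-bis(methoxymethoxy)-4-[(methoxymethoxy)methyl]benzaldehyde | O=Cc1c(OCOC)cc(COCOC)cc1OCOC | intermediate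
21 | 2,6-dihydroxy-4-(hydroxymethyl)benzaldehyde | O=Cc1c(O)cc(CO)cc1O | intermediate
22 | 2,6-bis(tert-butyldimethylsilyloxy)-4-[(tert-butyldimethylsilyloxy)methyl]benzaldehyde | O=Cc1c(O[Si](C)(C)C(C)(C)C)cc(CO[Si](C)(C)C(C)(C)C)cc1O[Si](C)(C)C(C)(C)C | intermediate
23 | racemic 1-{2,6-bis(TBSO)-4-[(TBSO)methyl]phenyl}prop-2-yn-1-ol | C#CC(O)c1c(O[Si](C)(C)C(C)(C)C)cc(CO[Si](C)(C)C(C)(C)C)cc1O[Si](C)(C)C(C)(C)C | intermediate
24 | methyl 2-bromoacrylate | C=C(Br)C(=O)OC | starting material
25 | exo,exo-cis coupling product (Bq S, Bh R; acrylate on Cy, propargylic alcohol alkyne on Cx; carbinol epimers) | OC(C#C[C@H]2[C@@H](C(=C)C(=O)OC)[C@H]1O[C@]2(c3c(O[Si]4(C(C)(C)C)C(C)(C)C)cccc3O[Si](C)(C)C(C)(C)C)c2c(O4)cc(C)c(OCCC(C)(C)OC(C)=O)c21)c1c(O[Si](C)(C)C(C)(C)C)cc(CO[Si](C)(C)C(C)(C)C)cc1O[Si](C)(C)C(C)(C)C | intermediate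
26 | triol from 25 (glycol ester on Cy; carbinol epimers) | OC(C#C[C@H]2[C@@H](C(O)(CO)C(=O)OC)[C@H]1O[C@]2(c3c(O[Si]4(C(C)(C)C)C(C)(C)C)cccc3O[Si](C)(C)C(C)(C)C)c2c(O4)cc(C)c(OCCC(C)(C)OC(C)=O)c21)c1c(O[Si](C)(C)C(C)(C)C)cc(CO[Si](C)(C)C(C)(C)C)cc1O[Si](C)(C)C(C)(C)C | intermediate
27 | ynone glycol, ring A fully silylated | O=C(C#C[C@H]2[C@@H](C(O)(CO)C(=O)OC)[C@H]1O[C@]2(c3c(O[Si]4(C(C)(C)C)C(C)(C)C)cccc3O[Si](C)(C)C(C)(C)C)c2c(O4)cc(C)c(OCCC(C)(C)OC(C)=O)c21)c1c(O[Si](C)(C)C(C)(C)C)cc(CO[Si](C)(C)C(C)(C)C)cc1O[Si](C)(C)C(C)(C)C | intermediate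
28 | ynone glycol, ring A phenols free | O=C(C#C[C@H]2[C@@H](C(O)(CO)C(=O)OC)[C@H]1O[C@]2(c3c(O[Si]4(C(C)(C)C)C(C)(C)C)cccc3O[Si](C)(C)C(C)(C)C)c2c(O4)cc(C)c(OCCC(C)(C)OC(C)=O)c21)c1c(O)cc(CO[Si](C)(C)C(C)(C)C)cc1O | intermediate
29 | exo-cis ynone α-ketoester (key-step precursor) | O=C(C#C[C@H]2[C@@H](C(=O)C(=O)OC)[C@H]1O[C@]2(c3c(O[Si]4(C(C)(C)C)C(C)(C)C)cccc3O[Si](C)(C)C(C)(C)C)c2c(O4)cc(C)c(OCCC(C)(C)OC(C)=O)c21)c1c(O)cc(CO[Si](C)(C)C(C)(C)C)cc1O | intermediate
30 | partly silylated aspergichromone B (ring A CH2OTBS, ring F OTBS, O8/ring F O bridged by Si(t-Bu)2; Cq S, Cx R, Cy R, Bh R, Bq S) | COC(=O)[C@@]1(O)c2c(oc3cc(CO[Si](C)(C)C(C)(C)C)cc(O)c3c2=O)[C@H]2[C@@H]1[C@H]1O[C@]2(c3c(O[Si]4(C(C)(C)C)C(C)(C)C)cccc3O[Si](C)(C)C(C)(C)C)c2c(O4)cc(C)c(OCCC(C)(C)OC(C)=O)c21 | intermediate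
31 | aspergichromone B (Cq S, Cx R, Cy R, Bh R, Bq S) | COC(=O)[C@@]1(O)c2c(oc3cc(CO)cc(O)c3c2=O)[C@H]2[C@@H]1[C@H]1O[C@]2(c2c(O)cccc2O)c2c(O)cc(C)c(OCCC(C)(C)OC(C)=O)c21 | target

**Step count and risks**

Total: 21 steps. Longest linear sequence: 15 steps (1, 2, 3, 5, 6, 7, 8, 9, 15–21).

Steps most likely to fail:

1. Step 20. The chromon-3-yl–palladium bond may be protonated before it adds to the ketone (ring B only), the phenol may attack 5-exo, the ketone may react on the wrong face, or acetate may trigger loss of the oxygen bridge. The fallback sets out from 28 and comes back at 30, closing the two rings separately with iodine as a placeholder. N-Iodosuccinimide in MeCN at 0 °C should close ring B by 6-endo iodocyclisation of the 2-hydroxyaryl ynone to the 3-iodochromone glycol F1. NaIO4–SiO2 then cleaves the glycol to the 3-iodochromone α-ketoester F2. An intramolecular Nozaki–Hiyama–Kishi reaction (CrCl2, NiCl2 cat., DMF, rt) adds the C3 carbon to the ketone and closes ring C, giving 30.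

2. Step 15. The norbornyl–palladium intermediate may open the oxygen bridge, attack the acrylate double bond (3-exo), or be bypassed by direct vinyl–alkyne coupling; the amine base may also consume the bromoacrylate, and carbopalladation may take the opposite regiochemistry. The fallback sets out from 23 and comes back at 25, replacing the copper/amine termination by a base-free Stille-type transmetalation. TESCl/imidazole gives the propargylic triethylsilyl ether F3. n-BuLi at −78 °C followed by Bu3SnCl gives the alkynylstannane F4. Pd(PPh3)4 in toluene at 70 °C couples 16, 24 and F4 to the coupled triethylsilyl ether F5. PPTS in MeOH at 0 °C removes the triethylsilyl group and gives 25.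

3. Step 7. The aryne may be captured by the lithium alkoxide, by the amide or by a second molecule instead of the tethered furan if the eight-membered transition state is too strained. The fallback sets out from 6 and 9 and comes back at 14, using an intermolecular cycloaddition and installing the silicon bridge afterwards. TBSCl/imidazole converts 6 into the aryl silyl ether F6 and 9 into the bis-silyl furan F7. LiTMP with F6 in the presence of excess F7 (THF, −78 °C → rt) should give both regioisomeric cycloadducts; chromatography isolates the tris-silyl oxabenzonorbornadiene F8 with ring F beside the silyloxy group. Bu4NF/AcOH gives the triphenol F9. t-Bu2Si(OTf)2 with 2,6-lutidine bridges the only two phenol oxygens within reach of one silicon (O8 and a ring F oxygen), giving the silylene phenol F10. TBSCl/imidazole then gives 14.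

**Further compounds**

F1 | step 20 | 3-iodochromone glycol (ring B closed, iodine on chromone C3, glycol ester on Cy) | O=c1c(I)c([C@H]2[C@@H](C(O)(CO)C(=O)OC)[C@H]3O[C@]2(c4c(O[Si]5(C(C)(C)C)C(C)(C)C)cccc4O[Si](C)(C)C(C)(C)C)c2c(O5)cc(C)c(OCCC(C)(C)OC(C)=O)c23)oc2cc(CO[Si](C)(C)C(C)(C)C)cc(O)c12
F2 | step 20 | 3-iodochromone α-ketoester | O=c1c(I)c([C@H]2[C@@H](C(=O)C(=O)OC)[C@H]3O[C@]2(c4c(O[Si]5(C(C)(C)C)C(C)(C)C)cccc4O[Si](C)(C)C(C)(C)C)c2c(O5)cc(C)c(OCCC(C)(C)OC(C)=O)c23)oc2cc(CO[Si](C)(C)C(C)(C)C)cc(O)c12
F3 | step 15 | propargylic triethylsilyl ether of 23 | C#CC(O[Si](CC)(CC)CC)c1c(O[Si](C)(C)C(C)(C)C)cc(CO[Si](C)(C)C(C)(C)C)cc1O[Si](C)(C)C(C)(C)C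
F4 | step 15 | tributylstannyl alkyne from F3 | CCCC[Sn](CCCC)(CCCC)C#CC(O[Si](CC)(CC)CC)c1c(O[Si](C)(C)C(C)(C)C)cc(CO[Si](C)(C)C(C)(C)C)cc1O[Si](C)(C)C(C)(C)C
F5 | step 15 | triethylsilyl ether of 25 | CC[Si](CC)(CC)OC(C#C[C@H]2[C@@H](C(=C)C(=O)OC)[C@H]1O[C@]2(c3c(O[Si]4(C(C)(C)C)C(C)(C)C)cccc3O[Si](C)(C)C(C)(C)C)c2c(O4)cc(C)c(OCCC(C)(C)OC(C)=O)c21)c1c(O[Si](C)(C)C(C)(C)C)cc(CO[Si](C)(C)C(C)(C)C)cc1O[Si](C)(C)C(C)(C)C
F6 | step 7 | TBS ether of phenol 6 | CC(C)(O)CCOc1cc(Br)c(O[Si](C)(C)C(C)(C)C)cc1C
F7 | step 7 | 2-[2,6-bis(tert-butyldimethylsilyloxy)phenyl]furan | CC(C)(C)[Si](C)(C)Oc1cccc(O[Si](C)(C)C(C)(C)C)c1-c1ccco1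
F8 | step 7 | racemic tris-TBS oxabenzonorbornadiene alcohol (untethered) | C1=CC2OC1(c3c(O[Si](C)(C)C(C)(C)C)cccc3O[Si](C)(C)C(C)(C)C)c1c(O[Si](C)(C)C(C)(C)C)cc(C)c(OCCC(C)(C)O)c12
F9 | step 7 | racemic oxabenzonorbornadiene triphenol | C1=CC2OC1(c3c(O)cccc3O)c1c(O)cc(C)c(OCCC(C)(C)O)c12
F10 | step 7 | racemic silylene-bridged oxabenzonorbornadiene with one free ring F phenol | C1=CC2OC1(c3c(O[Si]4(C(C)(C)C)C(C)(C)C)cccc3O)c1c(O4)cc(C)c(OCCC(C)(C)O)c12
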